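**Retrosynthetic overview**
- The C6–CH2 bond to the pyranone is cut last: a one-carbon iminium links the 5,7-dihydroxy-8-senecioyl flavanone to 6-ethyl-4-hydroxy-5-methyl-2-pyranone, itself made from 3-pentanone and malonyl dichloride.
- The C8 senecioyl group comes from a carbonylative Stille coupling of a C8 iodide; the iodide comes from iodination of the 5,7-di-O-benzyl flavanone.
- Ring C (O1–C2 bond) is closed by a Mitsunobu reaction of an (R)-β-hydroxy ketone onto its only free phenol, with inversion to (2S).
- The strategy rests on C4a of ring A: it carries the C4 acyl carbon and sits between the O1-bearing C8a and the oxygenated C5. A 3-alkoxyaryne inserting into the C–O bond of a carboxylic acid gives exactly this pattern, so C8a–O and C4a–C4 are formed together from a 3,5-bis(benzyloxy)aryne and (R)-3-silyloxy-3-phenylpropanoic acid.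
- Ring order: ring A and the phenyl ring B are bought, ring C closes by Mitsunobu, and the pyranone ring is built separately and joined last.

Key step: step 5

Remark: the carbinol is carried as its triisopropylsilyl (TIPS) ether because it has to survive fluoride in hot THF; tributyl(2-methylprop-1-en-1-yl)stannane and Eschenmoser's salt (Me2N=CH2+ I−) are taken as purchased reagents.

**Step 1**
Reactants: 1 3,5-bis(benzyloxy)phenol
Product: 2 2-bromo-3,5-bis(benzyloxy)phenol
Conditions: NBS (1.0 equiv), CH2Cl2, −78 °C to rt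
Reagents that add atoms: N-bromosuccinimide, O=C1CCC(=O)N1Br
Why: Electrophilic aromatic bromination in a non-polar solvent should go ortho to the free hydroxyl (hydrogen-bonded delivery of NBS), since the para position is shielded by two benzyloxy groups.

**Step 2**
Reactants: 2 2-bromo-3,5-bis(benzyloxy)phenol
Product: 3 [2-bromo-3,5-bis(benzyloxy)phenoxy]trimethylsilane
Conditions: (Me3Si)2NH, THF, 70 °C; concentrate
Reagents that add atoms: hexamethyldisilazane, C[Si](C)(C)N[Si](C)(C)C
Why: O-silylation of a phenol with hexamethyldisilazane is clean and leaves only ammonia, so the crude silyl ether can be used directly.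

**Step 3**
Reactants: 3 [2-bromo-3,5-bis(benzyloxy)phenoxy]trimethylsilane
Product: 6 3,5-bis(benzyloxy)-2-(trimethylsilyl)phenyl trifluoromethanesulfonate, via aryllithium 4 (not isolated), via lithium 2-silylphenoxide 5 (not isolated)
Conditions: n-BuLi, THF, −100 to −80 °C; then Tf2O, −100 to −80 °C
Reagents that add atoms: trifluoromethanesulfonic anhydride, O=S(=O)(OS(=O)(=O)C(F)(F)F)C(F)(F)F; n-butyllithium, [Li]CCCC (lithium of 4 and 5 only)
Why: Bromine–lithium exchange followed by 1,3 O→C silyl migration (retro-Brook rearrangement) should give the C-silyl phenoxide, which is triflated in the same flask, the standard way to ortho-silylaryl triflates.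

**Step 4**
Reactants: 7 (R)-3-hydroxy-3-phenylpropanoic acid
Product: 9 (3R)-3-phenyl-3-(triisopropylsilyloxy)propanoic acid, via bis-silylated ester 8 (not isolated)
Conditions: TIPSOTf (2.3 equiv), 2,6-lutidine, CH2Cl2, 0 °C to rt; then K2CO3, MeOH/THF/H2O, rt; aq HCl to pH 3
Reagents that add atoms: triisopropylsilyl trifluoromethanesulfonate, CC(C)[Si](OS(=O)(=O)C(F)(F)F)(C(C)C)C(C)C
Why: Silylation of both hydroxyl and carboxyl groups followed by selective carbonate cleavage of the far more labile silyl ester should leave the secondary silyl ether, with the (R) stereocenter untouched.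

**Step 5**
Reactants: 6 3,5-bis(benzyloxy)-2-(trimethylsilyl)phenyl trifluoromethanesulfonate; 9 (3R)-3-phenyl-3-(triisopropylsilyloxy)propanoic acid
Product: 13 (3R)-1-[2,4-bis(benzyloxy)-6-hydroxyphenyl]-3-phenyl-3-(triisopropylsilyloxy)propan-1-one, via 3,5-bis(benzyloxy)benzyne 10 (not isolated), via ortho-acyloxyaryl anion 11 (not isolated), via benzoxetane alkoxide 12 (not isolated)
Conditions: 6 (1.5 equiv), CsF (4 equiv), THF, 110 °C (sealed tube); aq NH4Cl
Reagents that add atoms: cesium fluoride, [Cs+].[F-] (cesium of 11 and 12 only)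
Why: CsF removes the trimethylsilyl group of 6 and triflate leaves to give aryne 10; the cesium carboxylate of 9 adds through oxygen to the aryne carbon remote from the flanking benzyloxy group (future C8a), so the aryl anion 11 forms at the carbon next to that σ-withdrawing oxygen (future C4a). The anion attacks the adjacent ester carbonyl (4-exo-trig) to give benzoxetane alkoxide 12, which opens to the chelated ortho-acyl phenoxide and thereby forms the C8a–O and C4a–C4 bonds; the four-membered ring is transient and no ring is retained. The closest known reaction type is the CsF-mediated insertion of arynes into the C–O bond of aliphatic and aromatic carboxylic acids in hot THF, which gives ortho-hydroxyaryl ketones. No stereocenter is created, and the (R)-carbinol lies two carbons from the reacting carbonyl and is not involved. The step needs regioselective addition to the unsymmetrical aryne, which the C–O dipole of the benzyloxy group beside the triple bond should secure, and it needs acyl transfer to outrun protonation and β-elimination, which aprotic THF, sparingly soluble CsF, the fluoride-resistant TIPS ether and the poorly enolisable chelated phenoxide product should favour.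

**Step 6**
Reactants: 13 (3R)-1-[2,4-bis(benzyloxy)-6-hydroxyphenyl]-3-phenyl-3-(triisopropylsilyloxy)propan-1-one
Product: 14 (3R)-1-[2,4-bis(benzyloxy)-6-hydroxyphenyl]-3-hydroxy-3-phenylpropan-1-one
Conditions: HF·pyridine, pyridine, THF, 0 °C to rt
Reagents that add atoms: none
Why: Fluoride-mediated Si–O cleavage under buffered, weakly acidic conditions should free the carbinol without the retro-aldol or elimination that a basic fluoride source would invite, with (R) retained.

**Step 7**
Reactants: 14 (3R)-1-[2,4-bis(benzyloxy)-6-hydroxyphenyl]-3-hydroxy-3-phenylpropan-1-one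
Product: 15 (2S)-5,7-bis(benzyloxy)-2-phenyl-2,3-dihydro-4H-chromen-4-one
Conditions: PPh3, DIAD, THF, 0 °C to rt
Reagents that add atoms: none
Why: Intramolecular Mitsunobu etherification (6-exo-tet) should have the only free phenol displace the activated benzylic oxygen by SN2, which inverts the (R)-carbinol to (S) at C2.

**Step 8**
Reactants: 15 (2S)-5,7-bis(benzyloxy)-2-phenyl-2,3-dihydro-4H-chromen-4-one
Product: 16 (2S)-5,7-bis(benzyloxy)-8-iodo-2-phenyl-2,3-dihydro-4H-chromen-4-one
Conditions: NIS, TFA (cat.), MeCN, 0 °C to rt, dark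
Reagents that add atoms: N-iodosuccinimide, O=C1CCC(=O)N1I
Why: Electrophilic aromatic iodination of the fully O-alkylated ring A should go to C8, which lies between the tied-back ring oxygen O1 and one benzyloxy group, whereas C6 is shielded by two freely rotating benzyloxy groups; this is the preference known for 5,7-dialkoxy flavonoids, and C2 is not affected.

**Step 9**
Reactants: 16 (2S)-5,7-bis(benzyloxy)-8-iodo-2-phenyl-2,3-dihydro-4H-chromen-4-one
Product: 17 (2S)-5,7-bis(benzyloxy)-8-(3-methylbut-2-enoyl)-2-phenyl-2,3-dihydro-4H-chromen-4-one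
Conditions: Pd2(dba)3 (5 mol%), AsPh3 (20 mol%), CO (3 atm), Bu3SnCH=CMe2, NMP, 70 °C
Reagents that add atoms: carbon monoxide, [C-]#[O+]; tributyl(2-methylprop-1-en-1-yl)stannane, CC(C)=C[Sn](CCCC)(CCCC)CCCC
Why: Carbonylative Stille coupling (oxidative addition, CO insertion, transmetalation, reductive elimination) should give the aryl alkenyl ketone under neutral conditions that do not open the flavanone or racemise C2.

**Step 10**
Reactants: 17 (2S)-5,7-bis(benzyloxy)-8-(3-methylbut-2-enoyl)-2-phenyl-2,3-dihydro-4H-chromen-4-one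
Product: 18 (2S)-5,7-dihydroxy-8-(3-methylbut-2-enoyl)-2-phenyl-2,3-dihydro-4H-chromen-4-one
Conditions: BCl3, C6HMe5, CH2Cl2, −78 °C; then MeOH/CHCl3, −78 °C
Reagents that add atoms: none
Why: BCl3 debenzylation with pentamethylbenzene as benzyl-cation scavenger should be fast at −78 °C because both benzyl ethers are ortho or peri to a chelating carbonyl, and the scavenger keeps the cation off the nucleophilic C6 while the enone and C2 are spared.

**Step 11**
Reactants: 19 3-pentanone
Product: 20 3-(trimethylsilyloxy)pent-2-ene (E/Z mixture)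
Conditions: TMSOTf, Et3N, CH2Cl2, 0 °C
Reagents that add atoms: trimethylsilyl trifluoromethanesulfonate, C[Si](C)(C)OS(=O)(=O)C(F)(F)F
Why: Soft enolisation and O-silylation of a symmetrical ketone gives a single constitutional silyl enol ether, whose double-bond geometry is irrelevant.

**Step 12**
Reactants: 20 3-(trimethylsilyloxy)pent-2-ene; 21 malonyl dichloride
Product: 23 6-ethyl-4-hydroxy-5-methyl-2H-pyran-2-one, via 4-methyl-3,5-dioxoheptanoyl chloride 22 (not isolated)
Conditions: Et2O, −78 °C to rt
Reagents that add atoms: none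
Why: C-acylation of the silyl enol ether by one acid chloride followed by lactonisation of the enol oxygen onto the second (6-exo-trig) and tautomerisation is the known route from silyl enol ethers and malonyl dichloride to 4-hydroxy-2-pyranones.

**Step 13**
Reactants: 18 (2S)-5,7-dihydroxy-8-(3-methylbut-2-enoyl)-2-phenyl-2,3-dihydro-4H-chromen-4-one; 23 6-ethyl-4-hydroxy-5-methyl-2H-pyran-2-one
Product: 26 (2S)-6-[(6-ethyl-4-hydroxy-5-methyl-2-oxo-2H-pyran-3-yl)methyl]-5,7-dihydroxy-8-(3-methylbut-2-enoyl)-2-phenyl-2,3-dihydro-4H-chromen-4-one, via pyranone Mannich base 24 (not isolated), via 3-methylidenepyrandione 25 (not isolated)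
Conditions: 23, Me2N=CH2+ I− (1.0 equiv), CH2Cl2, rt; then 18, MeCN, 40 °C
Reagents that add atoms: N,N-dimethylmethylideneammonium iodide (Eschenmoser's salt), C=[N+](C)C.[I-]
Why: Mannich aminomethylation of the pyranone at C3 and loss of dimethylammonium should give the electrophilic 3-methylidene dione, which the phloroglucinol-type ring A captures in a Friedel–Crafts/Michael addition at C6, its only free position, without base that could open the flavanone or close the senecioyl group onto the C7 hydroxyl.

**Compound list**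
1 | 3,5-bis(benzyloxy)phenol | Oc1cc(OCc2ccccc2)cc(OCc2ccccc2)c1 | starting material
2 | 2-bromo-3,5-bis(benzyloxy)phenol | Oc1cc(OCc2ccccc2)cc(OCc2ccccc2)c1Br | intermediate
3 | [2-bromo-3,5-bis(benzyloxy)phenoxy]trimethylsilane | C[Si](C)(C)Oc1cc(OCc2ccccc2)cc(OCc2ccccc2)c1Br | intermediate
4 | [2,4-bis(benzyloxy)-6-(trimethylsilyloxy)phenyl]lithium | C[Si](C)(C)Oc1cc(OCc2ccccc2)cc(OCc2ccccc2)c1[Li] | intermediate (not isolated)
5 | lithium 3,5-bis(benzyloxy)-2-(trimethylsilyl)phenoxide | [Li+].[O-]c1cc(OCc2ccccc2)cc(OCc2ccccc2)c1[Si](C)(C)C | intermediate (not isolated)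
6 | 3,5-bis(benzyloxy)-2-(trimethylsilyl)phenyl trifluoromethanesulfonate | C[Si](C)(C)c1c(OS(=O)(=O)C(F)(F)F)cc(OCc2ccccc2)cc1OCc1ccccc1 | intermediate
7 | (R)-3-hydroxy-3-phenylpropanoic acid | OC(=O)C[C@H](c1ccccc1)O | starting material
8 | triisopropylsilyl (3R)-3-phenyl-3-(triisopropylsilyloxy)propanoate | CC(C)[Si](C(C)C)(C(C)C)OC(=O)C[C@H](c1ccccc1)O[Si](C(C)C)(C(C)C)C(C)C | intermediate (not isolated)
9 | (3R)-3-phenyl-3-(triisopropylsilyloxy)propanoic acid | OC(=O)C[C@H](c1ccccc1)O[Si](C(C)C)(C(C)C)C(C)C | intermediate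
10 | 3,5-bis(benzyloxy)benzyne | C1#CC(OCc2ccccc2)=CC(OCc2ccccc2)=C1 | intermediate (not isolated)
11 | cesium 2,4-bis(benzyloxy)-6-{[(3R)-3-phenyl-3-(triisopropylsilyloxy)propanoyl]oxy}benzenide | [Cs+].O=C(C[C@H](c1ccccc1)O[Si](C(C)C)(C(C)C)C(C)C)Oc1cc(OCc2ccccc2)cc(OCc2ccccc2)[c-]1 | intermediate (not isolated)
12 | cesium 4,6-bis(benzyloxy)-2-[(2R)-2-phenyl-2-(triisopropylsilyloxy)ethyl]-2H-benzoxet-2-olate (either configuration at the ring carbon) | [Cs+].[O-]C1(C[C@H](c2ccccc2)O[Si](C(C)C)(C(C)C)C(C)C)Oc2cc(OCc3ccccc3)cc(OCc3ccccc3)c12 | intermediate (not isolated)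
13 | (3R)-1-[2,4-bis(benzyloxy)-6-hydroxyphenyl]-3-phenyl-3-(triisopropylsilyloxy)propan-1-one | O=C(C[C@H](c1ccccc1)O[Si](C(C)C)(C(C)C)C(C)C)c1c(O)cc(OCc2ccccc2)cc1OCc1ccccc1 | intermediate
14 | (3R)-1-[2,4-bis(benzyloxy)-6-hydroxyphenyl]-3-hydroxy-3-phenylpropan-1-one | O=C(C[C@H](c1ccccc1)O)c1c(O)cc(OCc2ccccc2)cc1OCc1ccccc1 | intermediate
15 | (2S)-5,7-bis(benzyloxy)-2-phenyl-2,3-dihydro-4H-chromen-4-one | O=C1C[C@@H](c2ccccc2)Oc2cc(OCc3ccccc3)cc(OCc3ccccc3)c12 | intermediate
16 | (2S)-5,7-bis(benzyloxy)-8-iodo-2-phenyl-2,3-dihydro-4H-chromen-4-one | O=C1C[C@@H](c2ccccc2)Oc2c(I)c(OCc3ccccc3)cc(OCc3ccccc3)c12 | intermediate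
17 | (2S)-5,7-bis(benzyloxy)-8-(3-methylbut-2-enoyl)-2-phenyl-2,3-dihydro-4H-chromen-4-one | O=C1C[C@@H](c2ccccc2)Oc2c(C(=O)C=C(C)C)c(OCc3ccccc3)cc(OCc3ccccc3)c12 | intermediate
18 | (2S)-5,7-dihydroxy-8-(3-methylbut-2-enoyl)-2-phenyl-2,3-dihydro-4H-chromen-4-one | O=C1C[C@@H](c2ccccc2)Oc2c(C(=O)C=C(C)C)c(O)cc(O)c12 | intermediate
19 | 3-pentanone | CCC(=O)CC | starting material
20 | 3-(trimethylsilyloxy)pent-2-ene (E/Z mixture) | CC=C(CC)O[Si](C)(C)C | intermediate
21 | malonyl dichloride | O=C(Cl)CC(=O)Cl | starting material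
22 | 4-methyl-3,5-dioxoheptanoyl chloride | CCC(=O)C(C)C(=O)CC(=O)Cl | intermediate (not isolated)
23 | 6-ethyl-4-hydroxy-5-methyl-2H-pyran-2-one | CCc1oc(=O)cc(O)c1C | intermediate
24 | 3-[(dimethylamino)methyl]-6-ethyl-4-hydroxy-5-methyl-2H-pyran-2-one hydroiodide | CCc1oc(=O)c(C[NH+](C)C)c(O)c1C.[I-] | intermediate (not isolated)
25 | 6-ethyl-5-methyl-3-methylidene-2H-pyran-2,4(3H)-dione | CCC1=C(C)C(=O)C(=C)C(=O)O1 | intermediate (not isolated)
26 | (2S)-6-[(6-ethyl-4-hydroxy-5-methyl-2-oxo-2H-pyran-3-yl)methyl]-5,7-dihydroxy-8-(3-methylbut-2-enoyl)-2-phenyl-2,3-dihydro-4H-chromen-4-one (CNP0311807.1) | CCc1oc(=O)c(Cc2c(O)c(C(=O)C=C(C)C)c3c(c2O)C(=O)C[C@@H](c2ccccc2)O3)c(O)c1C | target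

**Step count**
Total: 13 steps. Longest linear sequence: 10 steps (steps 1, 2, 3, 5, 6, 7, 8, 9, 10, 13).

**Steps most likely to fail**

Step 5 (aryne insertion). The aryl anion may be protonated, or may remove an α-hydrogen of its own ester, before the acyl shift; that would stop the reaction at the aryl ester. β-Elimination of silanolate in the hot, fluoride-containing medium would lead on to chalcone-derived, racemic material, and fluoride may also slowly cleave the silyl ether. The fallback sets out from 2 and 9 and returns at 13. Acid 9 would be converted (MeNHOMe·HCl, EDC·HCl, HOBt, i-Pr2NEt, CH2Cl2) into the Weinreb amide (3R)-N-methoxy-N-methyl-3-phenyl-3-(triisopropylsilyloxy)propanamide F1. Bromophenol 2 would be treated with n-BuLi (2.1 equiv, THF, −78 °C) to give lithium 3,5-bis(benzyloxy)-2-lithiophenoxide F2. Addition of F2 to F1 at −78 °C and aqueous work-up should give ketone 13 with the same ring pattern, without fluoride or heat.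

Step 9 (carbonylative Stille). Transmetalation or CO insertion at the doubly ortho-substituted, electron-rich aryl–palladium centre may be slow, which would lead to direct, CO-free alkenylation or to protodeiodination. The fallback sets out from 16 and returns at 17, with the coupling polarity reversed. Iodide 16 would be stannylated (Me3SnSnMe3, Pd(PPh3)4, toluene, 100 °C) to (2S)-5,7-bis(benzyloxy)-2-phenyl-8-(trimethylstannyl)-2,3-dihydro-4H-chromen-4-one F3. Stille acylation of F3 with 3-methylbut-2-enoyl chloride (PdCl2(PPh3)2, toluene, 60 °C) should then give 17 without a CO insertion step.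

Step 13 (methylene bridging). The methylidene dione may be captured by pyranone that is regenerated in the flask, giving the bis-pyranone homodimer. Attack by the doubly acylated ring A may also be sluggish, and forcing conditions would risk conjugate closure of the C7 hydroxyl onto the senecioyl group. The fallback sets out from 18 and returns at 26, with the one-carbon electrophile placed on the flavanone. Diol 18 would be aminomethylated at C6 with Eschenmoser's salt (CH2Cl2, rt) to (2S)-6-[(dimethylamino)methyl]-5,7-dihydroxy-8-(3-methylbut-2-enoyl)-2-phenyl-2,3-dihydro-4H-chromen-4-one F4. Heating F4 with pyranone 23 (dioxane, 80 °C) should expel dimethylamine through the ortho-quinone methide (2S)-5-hydroxy-6-methylidene-8-(3-methylbut-2-enoyl)-2-phenyl-2,3-dihydro-4H-chromene-4,7(6H)-dione F5, which the acidic pyranone alkylates at C3 to give 26.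

**Further compounds**
F1 | step 5 | (3R)-N-methoxy-N-methyl-3-phenyl-3-(triisopropylsilyloxy)propanamide | CON(C)C(=O)C[C@H](c1ccccc1)O[Si](C(C)C)(C(C)C)C(C)C
F2 | step 5 | lithium 3,5-bis(benzyloxy)-2-lithiophenoxide | [Li+].[O-]c1cc(OCc2ccccc2)cc(OCc2ccccc2)c1[Li]
F3 | step 9 | (2S)-5,7-bis(benzyloxy)-2-phenyl-8-(trimethylstannyl)-2,3-dihydro-4H-chromen-4-one | O=C1C[C@@H](c2ccccc2)Oc2c([Sn](C)(C)C)c(OCc3ccccc3)cc(OCc3ccccc3)c12
F4 | step 13 | (2S)-6-[(dimethylamino)methyl]-5,7-dihydroxy-8-(3-methylbut-2-enoyl)-2-phenyl-2,3-dihydro-4H-chromen-4-one | O=C1C[C@@H](c2ccccc2)Oc2c(C(=O)C=C(C)C)c(O)c(CN(C)C)c(O)c12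
F5 | step 13 | (2S)-5-hydroxy-6-methylidene-8-(3-methylbut-2-enoyl)-2-phenyl-2,3-dihydro-4H-chromene-4,7(6H)-dione | O=C1C[C@@H](c2ccccc2)OC2=C(C(=O)C=C(C)C)C(=O)C(=C)C(O)=C12
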